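**Plan**

1. Numbering (germacranolide): ring carbons C1–C10; the ether oxygen joins C1 and C4 (2,3-dihydrofuran O, C1, C2, C3, C4); butenolide C6, C7, C11, C12, O; C13 = CH2OAc; C14 and C15 = methyls on C10 and C4.
2. The retrosynthesis cuts, in this order: the two acetates; C5=C6 (opens the ten-membered ring); C7=C11 and O–C6 (butenolide); C6–C7; C1–C10; C3–C4.
3. Enabling feature: C4 is the quaternary ether carbon of the dihydrofuran ring and carries methyl C15 and C5. Its C3–C4 bond can stand where the C–H bond of a secondary methyl carbinol ether was, so the ring O–C1–C2–C3–C4 can be closed by carbenoid C–H insertion.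
4. Forward order: the dihydrofuran ring first (step 4); then the chain is joined at C1–C10; then the butenolide is closed; last the ten-membered carbocycle is closed at C5=C6.
5. Stereochemistry: C4 comes from (R)-propane-1,2-diol with retention in the insertion; C8 from a catalytic asymmetric glyoxylate-ene reaction; C10 from C8 by chelation-controlled ketone addition (1,3-anti); the C5=C6 geometry is imposed by the ring.

Key step: step 4

Remark: (R)-propane-1,2-diol, the reduction product of methyl (R)-lactate, is taken as the purchased chiral-pool material; the germacranolide atom numbers are used for all intermediates.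

**Route**

Step 1
Reactants: 1 (R)-propane-1,2-diol
Product: 2 (R)-1-(triisopropylsilyloxy)propan-2-ol
Conditions: TIPSCl, imidazole, CH2Cl2, 0 °C → rt
Reagents that add atoms: triisopropylsilyl chloride, CC(C)[Si](Cl)(C(C)C)C(C)C
Why: Silylation is much faster at the primary hydroxyl, so the bulky group goes to C5–O and leaves the secondary carbinol (future C4) free; TIPS is chosen because it must later resist NaH, KOt-Bu/DMSO and t-BuLi.

Step 2
Reactants: 2 (R)-1-(triisopropylsilyloxy)propan-2-ol; 3 bromoacetic acid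
Product: 4 2-{[(2R)-1-(triisopropylsilyloxy)propan-2-yl]oxy}acetic acid
Conditions: NaH, THF, 0 °C → rt; 1 M HCl work-up
Reagents that add atoms: none
Why: Williamson ether synthesis in which the sodium alkoxide of 2 displaces bromide from sodium bromoacetate at the carbon that becomes C1; the C4–O bond is not touched, so C4 keeps its configuration, and the hindered TIPS group resists 1,2-silyl migration.

Step 3
Reactants: 4 2-{[(2R)-1-(triisopropylsilyloxy)propan-2-yl]oxy}acetic acid; 5 (trimethylsilyl)diazomethane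
Product: 7 1-diazo-3-{[(2R)-1-(triisopropylsilyloxy)propan-2-yl]oxy}propan-2-one, via isobutyl carbonic mixed anhydride 6 (not isolated)
Conditions: i-BuOCOCl, N-methylmorpholine, THF, −15 °C; then 5, MeCN, 0 °C → rt
Reagents that add atoms: none
Why: Mixed-anhydride activation followed by C-acylation of the diazoalkane (Arndt–Eistert-type diazoketone synthesis) adds the carbenoid carbon C3; the C-silyl group is lost to the carbonate leaving group and the neutral conditions leave the silyl ether and C4 untouched.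

Step 4
Reactants: 7 1-diazo-3-{[(2R)-1-(triisopropylsilyloxy)propan-2-yl]oxy}propan-2-one
Product: 8 (5S)-5-methyl-5-[(triisopropylsilyloxy)methyl]dihydrofuran-3(2H)-one
Conditions: Rh2(OAc)4 (1 mol%), CH2Cl2, rt, slow addition of 7
Reagents that add atoms: none
Why: Rh2(OAc)4 (divalent rhodium) expels N2 from 7 to give an electrophilic rhodium carbenoid at C3, which inserts into the C4–H bond through a concerted three-centre transition state. The closest known reaction type is the dirhodium tetracarboxylate-catalysed intramolecular C–H insertion of alkoxymethyl diazoketones next to ether oxygen, which gives furan-3(2H)-ones. The five-membered ring O–C1–C2–C3–C4 closes by 1,5-insertion, forming the C3–C4 bond. The new quaternary centre C4 is controlled by the substrate alone: the C–C bond forms on the face the hydrogen occupied, so the carbinol configuration of 1 is carried over with retention (the descriptor becomes S only through the priority change). The step needs site selectivity for C4–H, which is secured because this tertiary, ether-activated C–H is the only one that closes a five-membered ring: insertion at the C5 methylene would need a six-membered ring, an ylide at the ring ether oxygen would be four-membered, and the bulky, weakly basic silyl ether oxygen is a poor ylide donor.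

Step 5
Reactants: 8 (5S)-5-methyl-5-[(triisopropylsilyloxy)methyl]dihydrofuran-3(2H)-one
Product: 9 (5S)-5-methyl-5-[(triisopropylsilyloxy)methyl]tetrahydrofuran-3-ol (both C3 epimers)
Conditions: NaBH4, MeOH, 0 °C
Reagents that add atoms: none
Why: Borohydride reduction of the C2 ketone; the new carbinol centre forms as a mixture of epimers, which is of no consequence because C2 becomes sp2 in step 7.

Step 6
Reactants: 9 (5S)-5-methyl-5-[(triisopropylsilyloxy)methyl]tetrahydrofuran-3-ol
Product: 10 (5S)-5-methyl-5-[(triisopropylsilyloxy)methyl]tetrahydrofuran-3-yl methanesulfonate (both C3 epimers)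
Conditions: MsCl, Et3N, CH2Cl2, 0 °C
Reagents that add atoms: methanesulfonyl chloride, CS(=O)(=O)Cl
Why: Sulfonylation (mesylate formation) turns the C2 oxygen into a leaving group.

Step 7
Reactants: 10 (5S)-5-methyl-5-[(triisopropylsilyloxy)methyl]tetrahydrofuran-3-yl methanesulfonate
Product: 12 (S)-2-methyl-2-[(triisopropylsilyloxy)methyl]-2,3-dihydrofuran, via 2,5-dihydrofuran isomer 11 (not isolated)
Conditions: KOt-Bu, DMSO, rt → 50 °C
Reagents that add atoms: none
Why: E2 elimination of the mesylate followed by base-mediated isomerisation of the allylic ether to the enol ether; because C4 is quaternary, the oxygen-conjugated C1=C2 double bond is the only possible end point.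

Step 8
Reactants: 13 ethyl glyoxylate; 14 isobutene
Product: 15 ethyl (S)-2-hydroxy-4-methylpent-4-enoate
Conditions: (S)-BINOL (10 mol%), TiCl2(O-i-Pr)2 (10 mol%), 4 Å MS, CH2Cl2, −30 °C
Reagents that add atoms: none
Why: Catalytic asymmetric carbonyl-ene (glyoxylate-ene) reaction in which the (S)-BINOL titanium Lewis acid binds the glyoxylate and leaves one aldehyde face open to isobutene, which should set C8 as (S); the enantiomeric catalyst is the one known to give (R)-hydroxy esters.

Step 9
Reactants: 15 ethyl (S)-2-hydroxy-4-methylpent-4-enoate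
Product: 16 (S)-2-hydroxy-N-methoxy-N,4-dimethylpent-4-enamide
Conditions: MeNH(OMe)·HCl, i-PrMgCl, THF, −20 → 0 °C
Reagents that add atoms: N,O-dimethylhydroxylamine hydrochloride, CNOC.Cl
Why: Aminolysis of the ester by the chloromagnesium amide of N,O-dimethylhydroxylamine gives the N-methoxy-N-methylamide; the C8 alkoxide formed first protects the α-centre from enolisation.

Step 10
Reactants: 16 (S)-2-hydroxy-N-methoxy-N,4-dimethylpent-4-enamide
Product: 17 (S)-2-hydroxy-N-methoxy-N-methyl-4-oxopentanamide
Conditions: O3, CH2Cl2/MeOH, −78 °C; then Me2S, −78 °C → rt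
Reagents that add atoms: ozone, [O-][O+]=O
Why: Ozonolysis of the 1,1-disubstituted alkene with reductive work-up unveils the C10 methyl ketone, while the amide and the carbinol are inert.

Step 11
Reactants: 18 diethyl (2-hydroxyethyl)phosphonate
Product: 19 diethyl [2-(tert-butyldimethylsilyloxy)ethyl]phosphonate
Conditions: TBSCl, imidazole, DMF, rt
Reagents that add atoms: tert-butyldimethylsilyl chloride, CC(C)(C)[Si](C)(C)Cl
Why: Silylation of the primary alcohol gives the C13 oxygen as a TBS ether, which is not a leaving group in the later carbanion and dienolate steps.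

Step 12
Reactants: 19 diethyl [2-(tert-butyldimethylsilyloxy)ethyl]phosphonate
Product: 21 3-(tert-butyldimethylsilyloxy)-2-(diethoxyphosphoryl)propanoic acid (racemic), via alpha-lithio phosphonate 20 (not isolated)
Conditions: LDA, THF, −78 °C; then CO2, −78 → 0 °C; cold 0.5 M HCl work-up
Reagents that add atoms: carbon dioxide, O=C=O
Why: Deprotonation alpha to phosphorus and carboxylation of the phosphonate carbanion install C12; at −78 °C the β-silyloxy carbanion should not eliminate, and the C11 centre is racemic but becomes sp2 in step 17.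

Step 13
Reactants: 12 (S)-2-methyl-2-[(triisopropylsilyloxy)methyl]-2,3-dihydrofuran; 17 (S)-2-hydroxy-N-methoxy-N-methyl-4-oxopentanamide
Product: 24 (2S,4S)-2,4-dihydroxy-N-methoxy-N-methyl-4-{(5S)-5-methyl-5-[(triisopropylsilyloxy)methyl]-4,5-dihydrofuran-2-yl}pentanamide, via 5-lithio-2,3-dihydrofuran 22 (not isolated), via chloromagnesium alkoxide 23 (not isolated)
Conditions: 12, t-BuLi, THF/pentane, −78 → 0 °C; 17, t-BuMgCl, THF, −78 °C; combine at −78 °C; pH 7 phosphate buffer
Reagents that add atoms: none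
Why: α-Lithiation of the cyclic enol ether at the vinylic C1–H and chelation-controlled 1,2-addition of the alkenyllithium to the methyl ketone of the magnesium aldolate 23, in which Mg bridges the C8 alkoxide, the C10 carbonyl and the amide so that attack comes from the chelate face opposite the C7 substituent and should set C10 as (S), 1,3-anti to C8, while the alkoxide-shielded N-methoxy-N-methylamide stays intact at −78 °C.

Step 14
Reactants: 24 (2S,4S)-2,4-dihydroxy-N-methoxy-N-methyl-4-{(5S)-5-methyl-5-[(triisopropylsilyloxy)methyl]-4,5-dihydrofuran-2-yl}pentanamide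
Product: 25 (2S,4S)-2,4-dihydroxy-4-[(5S)-5-(hydroxymethyl)-5-methyl-4,5-dihydrofuran-2-yl]-N-methoxy-N-methylpentanamide
Conditions: TBAF, THF, 0 °C → rt
Reagents that add atoms: none
Why: Fluoride desilylation frees C5–OH at a stage where no other silyl ether is present, so that C5 can be re-protected with the most labile group of the later set.

Step 15
Reactants: 25 (2S,4S)-2,4-dihydroxy-4-[(5S)-5-(hydroxymethyl)-5-methyl-4,5-dihydrofuran-2-yl]-N-methoxy-N-methylpentanamide
Product: 26 (2S,4S)-N-methoxy-N-methyl-4-{(5S)-5-methyl-5-[(triethylsilyloxy)methyl]-4,5-dihydrofuran-2-yl}-2,4-bis(triethylsilyloxy)pentanamide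
Conditions: TESOTf, 2,6-lutidine, CH2Cl2, −78 → 0 °C
Reagents that add atoms: triethylsilyl trifluoromethanesulfonate, CC[Si](CC)(CC)OS(=O)(=O)C(F)(F)F
Why: Persilylation with a silyl triflate and a hindered pyridine base covers the primary, secondary and tertiary hydroxyls alike, and the buffered, non-protic medium spares the enol ether.

Step 16
Reactants: 26 (2S,4S)-N-methoxy-N-methyl-4-{(5S)-5-methyl-5-[(triethylsilyloxy)methyl]-4,5-dihydrofuran-2-yl}-2,4-bis(triethylsilyloxy)pentanamide
Product: 27 (3S,5S)-1-chloro-5-{(5S)-5-methyl-5-[(triethylsilyloxy)methyl]-4,5-dihydrofuran-2-yl}-3,5-bis(triethylsilyloxy)hexan-2-one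
Conditions: ICH2Cl, MeLi·LiBr, THF, −78 °C; pH 7 buffer at −78 °C
Reagents that add atoms: chloroiodomethane, ClCI
Why: Acylation of a lithium carbenoid: chloromethyllithium made by iodine–lithium exchange adds to the N-methoxy-N-methylamide and the chelated tetrahedral intermediate collapses only on work-up, so the α-chloro ketone carrying C6 should form without over-addition.

Step 17
Reactants: 27 (3S,5S)-1-chloro-5-{(5S)-5-methyl-5-[(triethylsilyloxy)methyl]-4,5-dihydrofuran-2-yl}-3,5-bis(triethylsilyloxy)hexan-2-one; 21 3-(tert-butyldimethylsilyloxy)-2-(diethoxyphosphoryl)propanoic acid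
Product: 29 3-[(tert-butyldimethylsilyloxy)methyl]-4-{(1S,3S)-3-[(5S)-5-methyl-5-[(triethylsilyloxy)methyl]-4,5-dihydrofuran-2-yl]-1,3-bis(triethylsilyloxy)butyl}furan-2(5H)-one, via keto phosphonoacetate ester 28 (not isolated)
Conditions: 21, Cs2CO3, DMF, 0 °C → rt; then LiCl, DBU, 0 °C
Reagents that add atoms: none
Why: The caesium carboxylate of 21 displaces the chloride of the α-chloro ketone (SN2) and the phosphonate carbanion of 28 then closes the butenolide by intramolecular Horner–Wadsworth–Emmons olefination of the C7 ketone, the five-membered ring closure under LiCl/DBU being fast enough to spare the C8 centre next to the ketone.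

Step 18
Reactants: 29 (the butenolide of step 17)
Product: 30 (2S)-5-{(2S,4S)-4-[4-[(tert-butyldimethylsilyloxy)methyl]-5-oxo-2,5-dihydrofuran-3-yl]-2,4-bis(triethylsilyloxy)butan-2-yl}-2-methyl-2,3-dihydrofuran-2-carbaldehyde
Conditions: (COCl)2, DMSO, CH2Cl2, −78 → −40 °C; then Et3N, −78 → 0 °C
Reagents that add atoms: none
Why: Swern oxidation in its deprotective form: the chlorosulfonium reagent cleaves the primary TES ether in situ and oxidises C5 to the aldehyde, while the secondary and tertiary TES ethers and the primary TBS ether should survive.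

Step 19
Reactants: 30 (the aldehyde of step 18)
Product: 33 (4S,5E,8S,10S)-13-(tert-butyldimethylsilyloxy)-8,10-bis(triethylsilyloxy)-1,4-epoxygermacra-1,5,7(11)-trien-12,6-olide, via 2-silyloxyfuran aldehyde 31 (not isolated), via macrocyclic aldol silyl ether 32 (not isolated)
Conditions: TBSOTf, i-Pr2NEt, CH2Cl2 (2 mM), 0 °C → rt; then DBU, rt
Reagents that add atoms: none
Why: Soft enolisation gives the 2-silyloxyfuran 31, whose γ-carbon C6 adds to the non-enolisable C5 aldehyde in an intramolecular vinylogous Mukaiyama aldol reaction under high dilution, and DBU then expels silanolate from 32 (E1cB) to give the γ-alkylidene butenolide; the C5=C6 geometry (C4 cis to C7, E by priority) should be the only one the bridged ten-membered ring accommodates.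

Step 20
Reactants: 33 (the protected macrocycle of step 19)
Product: 34 (4S,5E,8S,10S)-8,10,13-trihydroxy-1,4-epoxygermacra-1,5,7(11)-trien-12,6-olide
Conditions: TBAF/AcOH (1:1), THF, 0 °C → rt
Reagents that add atoms: none
Why: Acetic acid-buffered fluoride desilylation removes both TES ethers and the TBS ether without opening the enol lactone or protonating the enol ether.

Step 21
Reactants: 34 (the triol of step 20)
Product: 35 (4S,5E,8S,10S)-8,13-diacetoxy-10-hydroxy-1,4-epoxygermacra-1,5,7(11)-trien-12,6-olide (target, CNP0144020.1)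
Conditions: Ac2O, pyridine, DMAP (cat.), CH2Cl2, 0 °C
Reagents that add atoms: acetic anhydride, CC(=O)OC(C)=O
Why: Acylation with Ac2O/pyridine acetylates the primary C13 and the secondary C8 hydroxyls, while the hindered tertiary C10 hydroxyl should not react at 0 °C.

**Compound list**

1 | (R)-propane-1,2-diol | C[C@@H](O)CO | starting material
2 | (R)-1-(triisopropylsilyloxy)propan-2-ol | C[C@@H](O)CO[Si](C(C)C)(C(C)C)C(C)C | intermediate
3 | bromoacetic acid | OC(=O)CBr | starting material
4 | 2-{[(2R)-1-(triisopropylsilyloxy)propan-2-yl]oxy}acetic acid | C[C@@H](OCC(=O)O)CO[Si](C(C)C)(C(C)C)C(C)C | intermediate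
5 | (trimethylsilyl)diazomethane | C[Si](C)(C)C=[N+]=[N-] | starting material
6 | isobutyl carbonic mixed anhydride of 4 | C[C@@H](OCC(=O)OC(=O)OCC(C)C)CO[Si](C(C)C)(C(C)C)C(C)C | intermediate (not isolated)
7 | 1-diazo-3-{[(2R)-1-(triisopropylsilyloxy)propan-2-yl]oxy}propan-2-one | C[C@@H](OCC(=O)C=[N+]=[N-])CO[Si](C(C)C)(C(C)C)C(C)C | intermediate
8 | (5S)-5-methyl-5-[(triisopropylsilyloxy)methyl]dihydrofuran-3(2H)-one | C[C@@]1(CO[Si](C(C)C)(C(C)C)C(C)C)CC(=O)CO1 | intermediate
9 | (5S)-5-methyl-5-[(triisopropylsilyloxy)methyl]tetrahydrofuran-3-ol, both C3 epimers | C[C@@]1(CO[Si](C(C)C)(C(C)C)C(C)C)CC(O)CO1 | intermediate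
10 | (5S)-5-methyl-5-[(triisopropylsilyloxy)methyl]tetrahydrofuran-3-yl methanesulfonate, both C3 epimers | C[C@@]1(CO[Si](C(C)C)(C(C)C)C(C)C)CC(OS(C)(=O)=O)CO1 | intermediate
11 | (S)-2-methyl-2-[(triisopropylsilyloxy)methyl]-2,5-dihydrofuran | C[C@@]1(CO[Si](C(C)C)(C(C)C)C(C)C)C=CCO1 | intermediate (not isolated)
12 | (S)-2-methyl-2-[(triisopropylsilyloxy)methyl]-2,3-dihydrofuran | C[C@@]1(CO[Si](C(C)C)(C(C)C)C(C)C)CC=CO1 | intermediate
13 | ethyl glyoxylate | CCOC(=O)C=O | starting material
14 | isobutene | CC(C)=C | starting material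
15 | ethyl (S)-2-hydroxy-4-methylpent-4-enoate | CCOC(=O)[C@@H](O)CC(C)=C | intermediate
16 | (S)-2-hydroxy-N-methoxy-N,4-dimethylpent-4-enamide | CON(C)C(=O)[C@@H](O)CC(C)=C | intermediate
17 | (S)-2-hydroxy-N-methoxy-N-methyl-4-oxopentanamide | CON(C)C(=O)[C@@H](O)CC(C)=O | intermediate
18 | diethyl (2-hydroxyethyl)phosphonate | CCOP(=O)(CCO)OCC | starting material
19 | diethyl [2-(tert-butyldimethylsilyloxy)ethyl]phosphonate | CCOP(=O)(CCO[Si](C)(C)C(C)(C)C)OCC | intermediate
20 | alpha-lithio derivative of 19 | CCOP(=O)(C([Li])CO[Si](C)(C)C(C)(C)C)OCC | intermediate (not isolated)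
21 | 3-(tert-butyldimethylsilyloxy)-2-(diethoxyphosphoryl)propanoic acid (racemic) | CCOP(=O)(OCC)C(CO[Si](C)(C)C(C)(C)C)C(=O)O | intermediate
22 | (S)-5-lithio-2-methyl-2-[(triisopropylsilyloxy)methyl]-2,3-dihydrofuran | C[C@@]1(CO[Si](C(C)C)(C(C)C)C(C)C)CC=C([Li])O1 | intermediate (not isolated)
23 | chloromagnesium alkoxide of 17 | CON(C)C(=O)[C@@H](O[Mg]Cl)CC(C)=O | intermediate (not isolated)
24 | (2S,4S)-2,4-dihydroxy-N-methoxy-N-methyl-4-{(5S)-5-methyl-5-[(triisopropylsilyloxy)methyl]-4,5-dihydrofuran-2-yl}pentanamide | C[C@@]1(CO[Si](C(C)C)(C(C)C)C(C)C)CC=C(O1)[C@@](C)(O)C[C@H](O)C(=O)N(C)OC | intermediate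
25 | (2S,4S)-2,4-dihydroxy-4-[(5S)-5-(hydroxymethyl)-5-methyl-4,5-dihydrofuran-2-yl]-N-methoxy-N-methylpentanamide | C[C@@]1(CO)CC=C(O1)[C@@](C)(O)C[C@H](O)C(=O)N(C)OC | intermediate
26 | (2S,4S)-N-methoxy-N-methyl-4-{(5S)-5-methyl-5-[(triethylsilyloxy)methyl]-4,5-dihydrofuran-2-yl}-2,4-bis(triethylsilyloxy)pentanamide | C[C@@]1(CO[Si](CC)(CC)CC)CC=C(O1)[C@@](C)(O[Si](CC)(CC)CC)C[C@H](O[Si](CC)(CC)CC)C(=O)N(C)OC | intermediate
27 | (3S,5S)-1-chloro-5-{(5S)-5-methyl-5-[(triethylsilyloxy)methyl]-4,5-dihydrofuran-2-yl}-3,5-bis(triethylsilyloxy)hexan-2-one | C[C@@]1(CO[Si](CC)(CC)CC)CC=C(O1)[C@@](C)(O[Si](CC)(CC)CC)C[C@H](O[Si](CC)(CC)CC)C(=O)CCl | intermediate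
28 | (3S,5S)-5-{(5S)-5-methyl-5-[(triethylsilyloxy)methyl]-4,5-dihydrofuran-2-yl}-2-oxo-3,5-bis(triethylsilyloxy)hexyl 3-(tert-butyldimethylsilyloxy)-2-(diethoxyphosphoryl)propanoate | C[C@@]1(CO[Si](CC)(CC)CC)CC=C(O1)[C@@](C)(O[Si](CC)(CC)CC)C[C@H](O[Si](CC)(CC)CC)C(=O)COC(=O)C(CO[Si](C)(C)C(C)(C)C)P(=O)(OCC)OCC | intermediate (not isolated)
29 | 3-[(tert-butyldimethylsilyloxy)methyl]-4-{(1S,3S)-3-[(5S)-5-methyl-5-[(triethylsilyloxy)methyl]-4,5-dihydrofuran-2-yl]-1,3-bis(triethylsilyloxy)butyl}furan-2(5H)-one | C[C@@]1(CO[Si](CC)(CC)CC)CC=C(O1)[C@@](C)(O[Si](CC)(CC)CC)C[C@H](O[Si](CC)(CC)CC)C2=C(CO[Si](C)(C)C(C)(C)C)C(=O)OC2 | intermediate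
30 | (2S)-5-{(2S,4S)-4-[4-[(tert-butyldimethylsilyloxy)methyl]-5-oxo-2,5-dihydrofuran-3-yl]-2,4-bis(triethylsilyloxy)butan-2-yl}-2-methyl-2,3-dihydrofuran-2-carbaldehyde | C[C@@]1(C=O)CC=C(O1)[C@@](C)(O[Si](CC)(CC)CC)C[C@H](O[Si](CC)(CC)CC)C2=C(CO[Si](C)(C)C(C)(C)C)C(=O)OC2 | intermediate
31 | 2-(tert-butyldimethylsilyloxy)furan derived from 30 (furan C3 bears CH2OTBS, furan C4 bears C8) | C[C@@]1(C=O)CC=C(O1)[C@@](C)(O[Si](CC)(CC)CC)C[C@H](O[Si](CC)(CC)CC)c2coc(O[Si](C)(C)C(C)(C)C)c2CO[Si](C)(C)C(C)(C)C | intermediate (not isolated)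
32 | macrocyclic vinylogous aldol adduct, C5 silyl ether, C5–C6 single bond, mixture at C5 and C6 | C[C@@]1(C2O[Si](C)(C)C(C)(C)C)CC=C(O1)[C@@](C)(O[Si](CC)(CC)CC)C[C@H](O[Si](CC)(CC)CC)C3=C(CO[Si](C)(C)C(C)(C)C)C(=O)OC32 | intermediate (not isolated)
33 | (4S,5E,8S,10S)-13-(tert-butyldimethylsilyloxy)-8,10-bis(triethylsilyloxy)-1,4-epoxygermacra-1,5,7(11)-trien-12,6-olide | CC(C)(C)[Si](C)(C)OCC1=C2/C(=C\[C@]3(C)CC=C(O3)[C@@](C)(O[Si](CC)(CC)CC)C[C@@H]2O[Si](CC)(CC)CC)OC1=O | intermediate
34 | (4S,5E,8S,10S)-8,10,13-trihydroxy-1,4-epoxygermacra-1,5,7(11)-trien-12,6-olide | OCC1=C2/C(=C\[C@]3(C)CC=C(O3)[C@@](C)(O)C[C@@H]2O)OC1=O | intermediate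
35 | (4S,5E,8S,10S)-8,13-diacetoxy-10-hydroxy-1,4-epoxygermacra-1,5,7(11)-trien-12,6-olide | CC(=O)OCC1=C2/C(=C\[C@]3(C)CC=C(O3)[C@@](C)(O)C[C@@H]2OC(C)=O)OC1=O | target

**Count and risks**

Total step count: 21. Longest linear sequence: 16 steps (steps 1–7 and 13–21).

The three steps most likely to fail:

1. Step 19 (ring closure at C5=C6). The ten-membered ring may fail to close because of transannular strain, so that intermolecular aldol oligomerisation takes over. The silyl triflate may also attack the enol ether or ionise the allylic silyl ethers of the silyloxyfuran. Fallback, from 29 back to 33, closes the ring with a phosphonate carbanion instead of a Lewis-acid aldol. Soft enolisation of 29 (TBSOTf, Et3N) and bromination of the transient silyloxyfuran with NBS at −78 °C should give the γ-bromobutenolide F1. Arbuzov reaction with P(OMe)3 gives the γ-(dimethoxyphosphoryl)butenolide F2. Oxidation of the primary silyl ether as in step 18 gives the aldehyde F3. LiCl/DBU in MeCN under high dilution then closes the ring by intramolecular Horner–Wadsworth–Emmons olefination and gives 33.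

2. Step 13 (C10 centre). Facial selectivity may be poor if the magnesium chelate is not the reacting species, and the alkenyllithium may enolise the ketone or trigger retro-aldol cleavage of the aldolate. Fallback, from 12 back to 24, brings the two C10 substituents in the opposite order and corrects C8 afterwards. Lithiated 12 is added to the chloromagnesium alkoxide of (2R)-2-hydroxy-N1,N4-dimethoxy-N1,N4-dimethylbutanediamide F4, made from commercial dimethyl (R)-malate with MeNH(OMe)·HCl/i-PrMgCl. The alkoxide shields the near amide, so acylation at the distal amide should give the hydroxy ketone F5. MeMgBr (CH2Cl2/Et2O, −78 °C) then adds to the magnesium chelate of F5 with the small nucleophile anti to the C7 substituent, which gives the (2R,4S)-diol F6 with the required C10 configuration. Mitsunobu inversion at C8 with 4-nitrobenzoic acid (PPh3, DIAD) gives the (2S)-4-nitrobenzoate F7, and K2CO3/MeOH returns to 24.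

3. Step 18 (deprotective oxidation). The chlorosulfonium reagent may attack the electron-rich dihydrofuran enol ether, or the silyl ether cleavage may stall at the neopentyl primary position or spread to the secondary one. Fallback, from 29 back to 30, separates the two events. Selective removal of the primary TES ether with HF·pyridine buffered with excess pyridine (THF, 0 °C) gives the primary alcohol F8. Parikh–Doering oxidation (SO3·pyridine, DMSO, i-Pr2NEt), which involves no electrophilic chlorine species, then gives 30.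

**Further compounds**

F1 | step 19 | 5-bromo derivative of 29 (bromine on C6 of the butenolide) | C[C@@]1(CO[Si](CC)(CC)CC)CC=C(O1)[C@@](C)(O[Si](CC)(CC)CC)C[C@H](O[Si](CC)(CC)CC)C2=C(CO[Si](C)(C)C(C)(C)C)C(=O)OC2Br
F2 | step 19 | 5-(dimethoxyphosphoryl) derivative of 29 | C[C@@]1(CO[Si](CC)(CC)CC)CC=C(O1)[C@@](C)(O[Si](CC)(CC)CC)C[C@H](O[Si](CC)(CC)CC)C2=C(CO[Si](C)(C)C(C)(C)C)C(=O)OC2P(=O)(OC)OC
F3 | step 19 | 5-(dimethoxyphosphoryl) derivative of aldehyde 30 | C[C@@]1(C=O)CC=C(O1)[C@@](C)(O[Si](CC)(CC)CC)C[C@H](O[Si](CC)(CC)CC)C2=C(CO[Si](C)(C)C(C)(C)C)C(=O)OC2P(=O)(OC)OC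
F4 | step 13 | (2R)-2-hydroxy-N1,N4-dimethoxy-N1,N4-dimethylbutanediamide | CON(C)C(=O)[C@H](O)CC(=O)N(C)OC
F5 | step 13 | (2R)-2-hydroxy-N-methoxy-N-methyl-4-{(5S)-5-methyl-5-[(triisopropylsilyloxy)methyl]-4,5-dihydrofuran-2-yl}-4-oxobutanamide | C[C@@]1(CO[Si](C(C)C)(C(C)C)C(C)C)CC=C(O1)C(=O)C[C@@H](O)C(=O)N(C)OC
F6 | step 13 | (2R,4S)-2,4-dihydroxy-N-methoxy-N-methyl-4-{(5S)-5-methyl-5-[(triisopropylsilyloxy)methyl]-4,5-dihydrofuran-2-yl}pentanamide | C[C@@]1(CO[Si](C(C)C)(C(C)C)C(C)C)CC=C(O1)[C@@](C)(O)C[C@@H](O)C(=O)N(C)OC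
F7 | step 13 | (2S,4S)-4-hydroxy-1-[methoxy(methyl)amino]-4-{(5S)-5-methyl-5-[(triisopropylsilyloxy)methyl]-4,5-dihydrofuran-2-yl}-1-oxopentan-2-yl 4-nitrobenzoate | C[C@@]1(CO[Si](C(C)C)(C(C)C)C(C)C)CC=C(O1)[C@@](C)(O)C[C@H](OC(=O)c2ccc(cc2)[N+](=O)[O-])C(=O)N(C)OC
F8 | step 18 | primary alcohol from 29 (C5–OH free, other silyl ethers kept) | C[C@@]1(CO)CC=C(O1)[C@@](C)(O[Si](CC)(CC)CC)C[C@H](O[Si](CC)(CC)CC)C2=C(CO[Si](C)(C)C(C)(C)C)C(=O)OC2
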